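**Retrosynthetic overview**
- The Ar–CH2–Ar' bridge is cut last (Friedel–Crafts): 6-(hydroxymethyl)eugenin as electrophile, the (R)-6,8-dihydroxy-3,7-dimethylisochromanone as nucleophile, whose C5 is its only free aromatic position.
- The isochromanone comes from its dimethyl ether, and that from cutting the lactone C3–O bond: enantioselective hydroacyloxylation of an ortho-allylbenzoic acid closes the lactone ring and sets the only stereocenter in one step.
- The allyl acid comes from 2,4-dimethoxy-3-methylbenzoic acid by carboxylate-directed C–H allylation.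
- The hydroxymethyl chromone comes from 6-iodoeugenin, from eugenin, from symmetric 2',6'-dihydroxy-4'-methoxyacetophenone and ethyl acetate.
- Ring order: lactone ring (step 2) and pyranone ring (step 4) are made in separate branches; the two halves are joined in step 7.

Assumption: the sense of induction of the new cobalt step cannot be predicted with certainty; the two ligand enantiomers are equally available, and whichever delivers the (R)-lactone, as judged from the first run, is used.

**Step 1**
Reactants: 1 2,4-dimethoxy-3-methylbenzoic acid; 2 allyl acetate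
Product: 3 2,4-dimethoxy-3-methyl-6-(prop-2-en-1-yl)benzoic acid
Conditions: [RuCl2(p-cymene)]2 (2 mol%), K3PO4 (1.0 equiv), 2 (2 equiv), MeCN, 50 °C, 16 h; then 1 M HCl
Reagents that add atoms: allyl acetate, CC(=O)OCC=C
Why: Carboxylate-directed ortho C–H allylation (ruthenation by concerted metalation–deprotonation, alkene insertion, β-acetoxy elimination); C6 is the only C–H ortho to the carboxylate, so one mono-allylated product is possible and the alkene stays terminal.

**Step 2**
Reactants: 3 2,4-dimethoxy-3-methyl-6-(prop-2-en-1-yl)benzoic acid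
Product: 4 (3R)-6,8-dimethoxy-3,7-dimethyl-3,4-dihydro-1H-isochromen-1-one
Conditions: trans-N,N'-bis(3,5-di-tert-butylsalicylidene)-1,2-cyclohexanediaminocobalt, C36H52CoN2O2 (divalent cobalt, 5 mol%) as a single enantiomer chosen to give the (R)-lactone, N-fluoro-2,4,6-trimethylpyridinium tetrafluoroborate (1.3 equiv), PhSiH3 (1.1 equiv), acetone, −20 to 0 °C, Ar; recrystallisation to raise ee
Reagents that add atoms: none
Why: Proposed new method: enantioselective Markovnikov hydroacyloxylation (hydrolactonisation) of an ortho-allylbenzoic acid, in which a trivalent cobalt hydride (from the salen complex, the N–F oxidant and PhSiH3) transfers a hydrogen atom to the terminal alkene carbon, the secondary radical is captured and oxidised to a tetravalent alkylcobalt species, and the ortho-carboxyl group displaces cobalt with inversion in a 6-exo closure that forms the C3–O bond; the two diastereomeric alkylcobalt species interconvert by reversible Co–C homolysis and the rigid aryl tether fixes the carboxylate trajectory inside the chiral salen pocket, so one is displaced faster and the (R)-lactone results; closest known reaction type: cobalt–salen hydrogen-atom-transfer/radical-polar crossover hydroalkoxylation and hydroacyloxylation of unactivated alkenes, whose enantioselective forms are, to my knowledge, established mainly for five-membered cyclic ethers and not for six-membered benzo-fused lactones from 2-allylbenzoic acids.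

**Step 3**
Reactants: 4 (3R)-6,8-dimethoxy-3,7-dimethyl-3,4-dihydro-1H-isochromen-1-one
Product: 5 (3R)-6,8-dihydroxy-3,7-dimethyl-3,4-dihydro-1H-isochromen-1-one
Conditions: BBr3 (4 equiv), CH2Cl2, −78 °C to rt; H2O
Reagents that add atoms: none
Why: Lewis-acid cleavage of both aryl methyl ethers (the peri 8-OMe is chelation-assisted); the lactone and the non-enolisable C3 stereocenter are not touched, and ee is rechecked by chiral HPLC.

**Step 4**
Reactants: 6 1-(2,6-dihydroxy-4-methoxyphenyl)ethan-1-one; 7 ethyl acetate
Product: 9 eugenin (5-hydroxy-7-methoxy-2-methyl-4H-chromen-4-one), via 1-(2,6-dihydroxy-4-methoxyphenyl)butane-1,3-dione 8 (not isolated)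
Conditions: NaH (5 equiv), 7 (10 equiv), THF, reflux; then conc. HCl, AcOH, 90 °C
Reagents that add atoms: ethyl acetate, CCOC(C)=O
Why: Claisen condensation of the ketone enolate with ethyl acetate followed by acid cyclodehydration (chromone synthesis); the two phenols are equivalent by symmetry, so only one chromone can form.

**Step 5**
Reactants: 9 eugenin; 10 benzyltrimethylammonium dichloroiodate
Product: 11 5-hydroxy-6-iodo-7-methoxy-2-methyl-4H-chromen-4-one
Conditions: 10 (1.05 equiv), CaCO3 (1.5 equiv), CH2Cl2/MeOH 5:2, rt
Reagents that add atoms: benzyltrimethylammonium dichloroiodate, C[N+](C)(C)Cc1ccccc1.Cl[I-]Cl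
Why: Mild electrophilic aromatic iodination; with the 5-OH free, this reagent iodinates 5-hydroxy-7-alkoxy flavones ortho to the hydroxyl (C6, not C8), and the 2-methylchromone should behave alike (checked by NOE between 7-OMe and the remaining H-8).

**Step 6**
Reactants: 11 5-hydroxy-6-iodo-7-methoxy-2-methyl-4H-chromen-4-one; 12 (tributylstannyl)methanol
Product: 13 5-hydroxy-6-(hydroxymethyl)-7-methoxy-2-methyl-4H-chromen-4-one
Conditions: Pd(PPh3)4 (5 mol%), 12 (1.5 equiv), 1,4-dioxane, 90 °C
Reagents that add atoms: (tributylstannyl)methanol, CCCC[Sn](CO)(CCCC)CCCC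
Why: Migita–Kosugi–Stille hydroxymethylation (oxidative addition of zerovalent palladium into the aryl C–I bond, transfer of CH2OH from tin) under neutral conditions that tolerate the free phenol and the chromone.

**Step 7**
Reactants: 13 5-hydroxy-6-(hydroxymethyl)-7-methoxy-2-methyl-4H-chromen-4-one; 5 (3R)-6,8-dihydroxy-3,7-dimethyl-3,4-dihydro-1H-isochromen-1-one
Product: 14 (3R)-6,8-dihydroxy-5-[(5-hydroxy-7-methoxy-2-methyl-4-oxo-4H-chromen-6-yl)methyl]-3,7-dimethyl-3,4-dihydro-1H-isochromen-1-one
Conditions: TsOH·H2O (10 mol%), (CF3)2CHOH, 40 °C; 5 in excess (1.5 equiv), 13 added slowly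
Reagents that add atoms: none
Why: Friedel–Crafts benzylation: acid ionises 13 to a benzylic cation/ortho-quinone methide stabilised by the 5-OH and 7-OMe, which is attacked by C5 of 5, its only unsubstituted aromatic carbon (ortho to 6-OH, para to 8-OH); the stereocenter is not involved.

**Compound list**
1 | 2,4-dimethoxy-3-methylbenzoic acid | COc1ccc(C(=O)O)c(OC)c1C | starting material
2 | allyl acetate | CC(=O)OCC=C | starting material
3 | 2,4-dimethoxy-3-methyl-6-(prop-2-en-1-yl)benzoic acid | COc1cc(CC=C)c(C(=O)O)c(OC)c1C | intermediate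
4 | (3R)-6,8-dimethoxy-3,7-dimethyl-3,4-dihydro-1H-isochromen-1-one | C[C@@H]1Cc2cc(OC)c(C)c(OC)c2C(=O)O1 | intermediate
5 | (3R)-6,8-dihydroxy-3,7-dimethyl-3,4-dihydro-1H-isochromen-1-one | C[C@@H]1Cc2cc(O)c(C)c(O)c2C(=O)O1 | intermediate
6 | 1-(2,6-dihydroxy-4-methoxyphenyl)ethan-1-one | CC(=O)c1c(O)cc(OC)cc1O | starting material
7 | ethyl acetate | CCOC(C)=O | starting material
8 | 1-(2,6-dihydroxy-4-methoxyphenyl)butane-1,3-dione | CC(=O)CC(=O)c1c(O)cc(OC)cc1O | intermediate
9 | eugenin, 5-hydroxy-7-methoxy-2-methyl-4H-chromen-4-one | Cc1cc(=O)c2c(O)cc(OC)cc2o1 | intermediate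
10 | benzyltrimethylammonium dichloroiodate | C[N+](C)(C)Cc1ccccc1.Cl[I-]Cl | starting material
11 | 5-hydroxy-6-iodo-7-methoxy-2-methyl-4H-chromen-4-one | Cc1cc(=O)c2c(O)c(I)c(OC)cc2o1 | intermediate
12 | (tributylstannyl)methanol | CCCC[Sn](CO)(CCCC)CCCC | starting material
13 | 5-hydroxy-6-(hydroxymethyl)-7-methoxy-2-methyl-4H-chromen-4-one | Cc1cc(=O)c2c(O)c(CO)c(OC)cc2o1 | intermediate
14 | (3R)-6,8-dihydroxy-5-[(5-hydroxy-7-methoxy-2-methyl-4-oxo-4H-chromen-6-yl)methyl]-3,7-dimethyl-3,4-dihydro-1H-isochromen-1-one | COc1cc2oc(C)cc(=O)c2c(O)c1Cc1c(O)c(C)c(O)c2c1C[C@@H](C)OC2=O | target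

**Step count**
Total: 7 steps. Longest linear sequence: 4 steps (steps 1, 2, 3, 7, or steps 4, 5, 6, 7).

**Three steps most likely to fail**

Step 2 (the proposed new step). Risks are low ee, alkene isomerisation to the propenylarene, or plain reduction. The fallback uses known chemistry, sets out from 1 and comes back to the route at 4. The lithium carboxylate of 1 is lithiated at C6 (the only C–H ortho to the carboxylate) with s-BuLi/TMEDA (2.2 equiv) in THF at −78 °C. The aryllithium opens (R)-propylene oxide at its CH2 terminus in the presence of BF3·OEt2 at −78 °C, leaving the stereocenter untouched, to give (R)-6-(2-hydroxypropyl)-2,4-dimethoxy-3-methylbenzoic acid F1. TsOH in toluene at 80 °C lactonises it to 4. The configuration then comes from the chiral pool instead of from catalysis.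

Step 6. The iodide is flanked by OH and OMe, so transfer of CH2OH from tin may be slow and protodeiodination may compete. The fallback sets out from 11 and comes back at 13. Suzuki–Miyaura vinylation (CH2=CHBF3K, PdCl2(dppf), Cs2CO3, THF/H2O, 70 °C) gives 5-hydroxy-7-methoxy-2-methyl-6-vinyl-4H-chromen-4-one F2. Lemieux–Johnson cleavage (OsO4 cat., NaIO4, 2,6-lutidine, dioxane/H2O) gives 5-hydroxy-7-methoxy-2-methyl-4-oxo-4H-chromene-6-carbaldehyde F3. NaBH4 in MeOH at 0 °C then reduces the aldehyde to 13.

Step 7. The cation from 13 may be trapped by C8 of another chromone (self-condensation) or by oxygen instead of C5 of 5. The fallback sets out from 13 and 5 and comes back at 14; it replaces cation chemistry by carbonyl addition and reduction. MnO2 in CH2Cl2 oxidises 13 to the aldehyde F3 (the same compound as in the fallback to step 6). The bis(bromomagnesium) phenoxide of 5 (EtMgBr, CH2Cl2/toluene, 0 °C to rt) adds to it ortho-specifically at C5 through a magnesium-chelated transition state, giving (3R)-6,8-dihydroxy-5-[hydroxy(5-hydroxy-7-methoxy-2-methyl-4-oxo-4H-chromen-6-yl)methyl]-3,7-dimethyl-3,4-dihydro-1H-isochromen-1-one F4 as a mixture of carbinol epimers. Ionic hydrogenation (Et3SiH, TFA, CH2Cl2, 0 °C) removes the doubly benzylic hydroxyl and gives 14.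

**Further compounds**
F1 | step 2 | (R)-6-(2-hydroxypropyl)-2,4-dimethoxy-3-methylbenzoic acid | COc1cc(C[C@@H](C)O)c(C(=O)O)c(OC)c1C
F2 | step 6 | 5-hydroxy-7-methoxy-2-methyl-6-vinyl-4H-chromen-4-one | Cc1cc(=O)c2c(O)c(C=C)c(OC)cc2o1
F3 | step 6 | 5-hydroxy-7-methoxy-2-methyl-4-oxo-4H-chromene-6-carbaldehyde | Cc1cc(=O)c2c(O)c(C=O)c(OC)cc2o1
F4 | step 7 | (3R)-6,8-dihydroxy-5-[hydroxy(5-hydroxy-7-methoxy-2-methyl-4-oxo-4H-chromen-6-yl)methyl]-3,7-dimethyl-3,4-dihydro-1H-isochromen-1-one | COc1cc2oc(C)cc(=O)c2c(O)c1C(O)c1c(O)c(C)c(O)c2c1C[C@@H](C)OC2=O
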